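The numbers of this flask belong to no real substance; the result is computed.

Read ash, birch and larch at 40 h and the tank alder at its outlet, and ask how much target stands there, a product made from intermediate C while it is lost to over-reaction product.

| flask | substrate | coupling partner | time | remark |
|---|---|---|---|---|
| ash | 0.050 M | 0.125 M (fed, over 32.0 h) | 40 h | a stirred flask in which coupling partner is dosed at a steady rate over 32.0 h without added volume, worked up at 40 h |
| alder | 0.050 M | 0.125 M |  | one stirred flow tank at steady state, fed with the mixture as stated, mean residence time 40 h |
| birch | 0.050 M (fed, over 32.0 h) | 0.125 M | 40 h | all but substrate at the start; substrate goes in evenly over 32.0 h, the run ends at 40 h |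
| larch | 0.050 M | 0.125 M | 40 h | everything together in a closed stirred flask, run for 40 h |

    substrate ⇌ intermediate A (K1 = 15, k1 = 0.0082 min⁻¹)
    substrate ⇌ intermediate B (K2 = 1.4, k2 = 0.025 min⁻¹)
    intermediate A → intermediate C (k3 = 0.020 min⁻¹)
    coupling partner + intermediate B ⇌ intermediate D (K4 = 1.3 L mol⁻¹, k4 = 0.015 L mol⁻¹ min⁻¹)
    coupling partner + intermediate C → target (k5 = 0.026 L mol⁻¹ min⁻¹)
    coupling partner + intermediate D → side product (k6 = 0.043 L mol⁻¹ min⁻¹)
    target → over-reaction product (k7 = 0.0026 min⁻¹)

- the stated concentrations are those of everything mixed, before any reaction; amounts are the same in each set-up
- the feed brings no volume worth counting
- run time (ash): 40 h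

* the set-up with the highest amount of target at the outlet or at the end, in percent of the substrate put in ("none" if the first two lie within 2 percentage points) (ash / alder / birch / larch / none)
* amount of target at the outlet or at the end, in percent of the substrate put in, ash
* amount of target at the outlet or at the end, in percent of the substrate put in, alder
* amount of target at the outlet or at the end, in percent of the substrate put in, birch
* amount of target at the outlet or at the end, in percent of the substrate put in, larch

Define the holding ratio H as the target standing per intermediate C when making and losing balance. Its numerator is the pseudo-first-order making constant, 0.026 L mol⁻¹ min⁻¹ times the partner level P. Its denominator is the loss constant, 0.0026 min⁻¹ plus the flushing rate D. In the tank alder, D is the inverse residence time, 4.17 × 10⁻⁴ min⁻¹; in a flask without outflow it drops out.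

Start with alder, where the balances are algebra. Treat the partner as the large thing and the substrate as the correction. If the whole substrate charge passes through, P is 0.0750 M and the making constant is 0.00195 min⁻¹, faster than flushing. So intermediate C holds 17.6% of the substrate fed, H is 0.646, and target is 11.4%.

The weak link is the assumption that the feed reaches intermediate C, so reforge it. Substrate and intermediate B interconvert faster than substrate passes to intermediate A, so treat them as one pool in which a fraction 0.417 is free substrate. Leaving the path through intermediate D out of this estimate, the pool drains at 0.00342 min⁻¹ against flushing, so reckon 89.1% of the feed past it. Intermediate A then passes on, since 0.020 min⁻¹ exceeds its return constant. The partner is spared accordingly: P rises to 0.0883 M, the making constant to 0.00230 min⁻¹, and intermediate C becomes 13.7%. The holding ratio, target per intermediate C, becomes 0.761. Commit to 10.4% of target for alder.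

The reckoning stops at the tank, because the other flasks change with time. There, use target's lifetime, 6.41 h, shorter than the run. Rank birch, fed until 8.00 h before the reading, above larch, charged at the start, without a figure.

The forecast named birch best, on “late substrate feeding with excess partner”, with 8% for ash, 9% for alder, less than my 10.4%, 16.5% for birch and 4.5% for larch.

The simulation gives 9.39% for ash, 9.67% for alder, 14.2% for birch and 3.45% for larch, so birch stands highest.

Strike the reaction of target to over-reaction product out of birch and target rises from 14.2% to 75.7%, so that reaction is the main reason birch stops where it does. H carries this loss in its denominator: on the 13.1% of intermediate C in alder, H gives 9.97% of target against 9.67%. In the birch neighbour with 0.031 M of partner, 37.2% of that charge remains at 40.0 h and the flask has no outflow, so H is 0.115; on 57.1% of intermediate C it gives 6.57% of target, and that flask holds 7.75%.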